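All runs come from a simulation with made-up constants; the scatter is artificial.

Start with one division. Monday's run, with 0.600 equivalents of coupling partner, levels off with target at 0.444 of the substrate charge, so it reads 0.740 for the yield on coupling partner, the target plateau per equivalent of partner charged.

in all of them: substrate 20 mM (fed, over 80 min); catalyst 20 µM
- Thursday's: coupling partner 24 mM; the very flask that is asked about, followed so far
- Monday's: coupling partner 12 mM; run made earlier
- flask: coupling partner 24.0 mM; time 15 d

| run | time / d | substrate / % | target / % |
|---|---|---|---|
| Thursday's | 0.833 | 0 | 51 |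
| Thursday's | 1.67 | 0 | 57 |
| Thursday's | 2.50 | 0 | 59 |
| Thursday's | 3.00 | 0 | 58 |
| Thursday's | 4.00 | 3 | 60 |
| Thursday's | 5.00 | 0 | 57 |
| Thursday's | 6.00 | 0 | 58 |
| Monday's | 0.833 | 0 | 36 |
| Monday's | 1.25 | 3 | 40 |
| Monday's | 2.08 | 2 | 46 |
| Monday's | 3.00 | 0 | 45 |
| Monday's | 5.00 | 0 | 45 |
| Monday's | 6.00 | 0 | 42 |
| Monday's | 10.0 | 0 | 44 |

(standard deviation of a reading: 2 percentage points)

- the reaction counts as stopped when no species that holds the substrate changes by six tenths of a point or more over the second half of the time

* at 15 d, what has stopped the reaction, if anything has (it is still moving / all of the substrate has reacted / no working catalyst is left)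
* conversion of substrate at 15 d
* amount of target at 15 d, in percent of the substrate charged

Two chemists dispute Thursday's flask. The first freezes the yield on partner: Thursday's flask has 1.20 equivalents, so its target should end near 0.888. The readings from 1.67 d on average 0.582, so she takes the missing 0.418 of the charge for a pool waiting on unused partner.

The second freezes the target itself. Reaching 0.888 by 15 d needs a climb of 0.0340 d⁻¹, which is faster than the 0.00231 d⁻¹ between Thursday's readings at 1.67 d and 6.00 d.

The forecast takes the second side: all of the substrate has reacted, conversion 100% (98.5% to 100%), target 58% (56% to 60%), reading Monday's run to mean “nothing slowly feeds or destroys the product”.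

The result for Thursday's flask: all of the substrate has reacted, with conversion 100% and target 58.5%, so the plateau stands. At 15.0 d its partner stands at 0% of the charge, so no unused partner is waiting. Its yield on partner is 0.487, lower than the 0.740 read from Monday's run, with twice the partner.

    substrate + catalyst → catalyst + intermediate (k = 3.10 M⁻¹ s⁻¹)
    coupling partner + catalyst + intermediate → catalyst + target (k = 100 M⁻² s⁻¹)
    2 coupling partner → self-condensation product (k = 1.40 × 10⁻⁴ M⁻¹ s⁻¹)
    substrate + intermediate → side product (k = 8.20 × 10⁻⁴ M⁻¹ s⁻¹)
    coupling partner + catalyst + target → catalyst + over-reaction product (k = 17.0 M⁻² s⁻¹)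

The first chemist's frozen yield comes closer with less partner. For a neighbour flask with 9.6 mM of partner, 0.740 gives target 0.355 of the charge, and that neighbour computes to 38.7%, a smaller gap than Thursday's flask showed.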